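Skeleton locants: C1 and C3 carry the tiglate and isovalerate, C4 is CMe2, C7 the ketone, C9 and C11 the methylated carbons. The route rests on cutting the cyclobutane C5–C6–C11–C10 at its opposite bonds C5–C10 and C6–C11, which also opens the six-membered ring C6–C7–C8–C9–C10–C11. Forward, one intramolecular ketene–alkene [2+2] cycloaddition forms both bonds, closes both rings and sets C6, C10 and C11. The precursor is an open-chain (E)-enoyl chloride: its vinylketene (C5=C6) is tied through C7–C8–C9 to the trisubstituted C10=C11 alkene, and one C9 methyl stereocentre, erased later, steers the facial sense. The C5 cyclobutanone then anchors the seven-membered ring.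

Key step: step 7

Remark 1: locants C1–C11 of the target skeleton (ring atoms in the sequence C1–C2–C3–C4–C5–C6–C7–C8–C9–C10–C11, with further bonds C5–C10, C6–C11 and C11–C1) are used for all intermediates; in these locants the target is (1R,3R,5S,6R,10R,11R).
Remark 2: the Ipc2BCl antipode in step 4 is assigned from the general Re-face preference of methyl ketone diisopinocampheylborinates made from (−)-Ipc2BCl; if a model aldol shows the opposite sense, (+)-Ipc2BCl takes its place.

Step 1
Reactants: 1 (S)-4-benzyl-3-propionyl-1,3-oxazolidin-2-one; 2 allyl iodide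
Product: 3 (S)-4-benzyl-3-[(R)-2-methylpent-4-enoyl]-1,3-oxazolidin-2-one
Conditions: NaN(SiMe3)2, THF, −78 °C; then 2, −78 to −45 °C
Reagents that add atoms: none
Why: Evans asymmetric alkylation, in which the chelated Z-sodium enolate is allylated on the face away from the benzyl group, should set the future C9 methyl stereocentre as (R).

Step 2
Reactants: 3 (S)-4-benzyl-3-[(R)-2-methylpent-4-enoyl]-1,3-oxazolidin-2-one
Product: 4 (R)-2-methylpent-4-en-1-ol
Conditions: LiBH4, H2O (1 equiv), Et2O, 0 °C
Reagents that add atoms: none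
Why: Borohydride reduction of the N-acyl oxazolidinone should release the primary alcohol without touching the stereocentre and return the auxiliary.

Step 3
Reactants: 4 (R)-2-methylpent-4-en-1-ol; 5 2-(triphenylphosphoranylidene)propanal
Product: 7 (2E,4R)-2,4-dimethylhepta-2,6-dienal, via (R)-2-methylpent-4-enal 6 (not isolated)
Conditions: Dess–Martin periodinane, NaHCO3, CH2Cl2, 0 °C to rt; then 5, toluene, 80 °C
Reagents that add atoms: none
Why: Dess–Martin oxidation followed in the same flask by a Wittig reaction of the stabilised ylide should give the (E)-trisubstituted enal (C10=C11 with the C1 aldehyde) while the epimerisable aldehyde 6 is never stored.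

Step 4
Reactants: 7 (2E,4R)-2,4-dimethylhepta-2,6-dienal; 8 3-methylbut-3-en-2-one
Product: 9 (5R,6E,8R)-5-hydroxy-2,6,8-trimethylundeca-1,6,10-trien-3-one
Conditions: 8, (−)-Ipc2BCl, Et3N, Et2O, 0 °C; then 7, −78 to −20 °C; then H2O2, pH 7 buffer, MeOH
Reagents that add atoms: none
Why: The boron-mediated aldol of the methyl ketone through its chiral diisopinocampheylborinate (Paterson aldol) should form C1–C2 with reagent-controlled attack on the Re face of the enal, which sets C1 as (R), the remote C9 centre having little influence.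

Step 5
Reactants: 9 (5R,6E,8R)-5-hydroxy-2,6,8-trimethylundeca-1,6,10-trien-3-one
Product: 10 (5R,6E,8R)-5-[(tert-butyldimethylsilyl)oxy]-2,6,8-trimethylundeca-1,6,10-trien-3-one
Conditions: TBSOTf, 2,6-lutidine, CH2Cl2, −78 °C
Reagents that add atoms: tert-butyldimethylsilyl triflate, CC(C)(C)[Si](C)(C)OS(=O)(=O)C(F)(F)F
Why: Silylation with the triflate and a hindered pyridine base should protect the β-hydroxy ketone at low temperature without retro-aldol or oxa-Michael closure.

Step 6
Reactants: 10 (5R,6E,8R)-5-[(tert-butyldimethylsilyl)oxy]-2,6,8-trimethylundeca-1,6,10-trien-3-one; 11 acrylic acid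
Product: 12 (2E,5R,6E,8R)-8-[(tert-butyldimethylsilyl)oxy]-5,7,11-trimethyl-10-oxododeca-2,6,11-trienoic acid
Conditions: 11 (5 equiv), second-generation Hoveyda–Grubbs catalyst (5 mol %), CH2Cl2, 40 °C
Reagents that add atoms: none
Why: Olefin cross-metathesis of the only monosubstituted alkene with acrylic acid should give the (E)-enoic acid (C5 carboxyl, C6=C7), the trisubstituted alkene and the 1,1-disubstituted enone alkene being far less reactive.

Step 7
Reactants: 12 (2E,5R,6E,8R)-8-[(tert-butyldimethylsilyl)oxy]-5,7,11-trimethyl-10-oxododeca-2,6,11-trienoic acid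
Product: 15 7-[(1R)-1-(tert-butyldimethylsilyloxy)-4-methyl-3-oxopent-4-enyl]-4,7-dimethylbicyclo[3.1.1]hept-2-en-6-one (C5 ketone; C9 R), via trienoyl chloride 13 (not isolated), via (Z)-vinylketene 14 (not isolated)
Conditions: (COCl)2, DMF (cat.), CH2Cl2, 0 °C to rt; evaporate; then slow addition to Et3N (5 equiv), toluene, 110 °C, 0.005 M
Reagents that add atoms: none
Why: Oxalyl chloride gives enoyl chloride 13, Et3N removes a C8 hydrogen (1,4-dehydrochlorination) to give the (Z)-vinylketene 14, and 14 undergoes a thermal, concerted but asynchronous [π2s+π2a] cycloaddition in which the electrophilic ketene carbon C5 bonds to the less substituted alkene carbon C10 while charge builds on tertiary C11, which bonds to C6. The closest known reaction type is the intramolecular cycloaddition of vinylketenes, made from α,β-unsaturated acid chlorides and Et3N, with a trisubstituted alkene held three atoms away, which gives bicyclo[3.1.1]heptan-6-ones. The cyclobutane C5–C6–C11–C10 closes in the bridged (crossed) mode and the six-membered ring C5–C6–C7–C8–C9–C10 closes through the C5–C10 bond along the three-atom tether, for which the (Z)-C7=C8 bond is obligatory. C6 and C10 are fixed by the tether (the C7–C9 bridge must be cis on the cyclobutane), C11 by suprafacial addition to the (E)-alkene (methyl syn to the bridge, C1 chain anti), and the absolute sense by C9, whose methyl avoids the A(1,3) clash with the C11 methyl and so lies on the face of C5. The step needs bridged rather than fused regiochemistry, which the polarisation of the trisubstituted alkene and the three-atom tether secure, and the Z ketene geometry, which syn-selective γ-deprotonation and its reversibility should supply.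

Step 8
Reactants: 15 7-[(1R)-1-(tert-butyldimethylsilyloxy)-4-methyl-3-oxopent-4-enyl]-4,7-dimethylbicyclo[3.1.1]hept-2-en-6-one
Product: 16 C5-hydroxy C3-keto tricycle (C1 OTBS; C4 gem-dimethyl; C7=C8 alkene; C9 R)
Conditions: [(Ph3P)CuH]6 (0.4 equiv), toluene, −40 °C to rt; then aqueous NH4Cl
Reagents that add atoms: none
Why: Copper hydride conjugate reduction of the isopropenyl ketone should give regiospecifically the tetrasubstituted C4 enolate, which adds to the strained C5 ketone in a reductive aldol cyclisation; the tether reaches C5 only from its exo face, so C4 ends anti to the C7–C9 bridge and the hydroxyl endo.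

Step 9
Reactants: 16 C5-hydroxy C3-keto tricycle
Product: 17 C5 methyl oxalate of 16
Conditions: methyl chlorooxoacetate, DMAP, pyridine, CH2Cl2, 0 °C to rt
Reagents that add atoms: methyl chlorooxoacetate, COC(=O)C(=O)Cl
Why: Acylation with the small, highly electrophilic oxalyl half-ester chloride under non-alkoxide conditions should derivatise the hindered tertiary alcohol without retro-aldol opening.

Step 10
Reactants: 17 C5 methyl oxalate of 16
Product: 18 C3-keto tricycle (C1 OTBS; C5 H; C7=C8 alkene; C9 R)
Conditions: Bu3SnH (0.5 M), AIBN, toluene, 110 °C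
Reagents that add atoms: none
Why: Barton–McCombie-type radical deoxygenation of the tertiary methyl oxalate should give the C5 radical, which can take hydrogen only on its endo lobe because C4 is held in the seven-membered ring, so C5 is fixed as in the target, and the high stannane concentration should outrun a 1,2-acyl shift.

Step 11
Reactants: 18 C3-keto tricycle
Product: 19 C3,C7-diketo tricycle with the C8=C9 enone (C1 OTBS)
Conditions: Rh2(cap)4 (dirhodium tetracaprolactamate, 1 mol %), t-BuOOH (5 equiv), K2CO3, CH2Cl2, rt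
Reagents that add atoms: tert-butyl hydroperoxide, CC(C)(C)OO
Why: Radical allylic oxidation should abstract the only reactive allylic hydrogen (C9–H, since C6–H is a bridgehead) and oxygenate the C7–C8–C9 allyl radical at secondary C7, which gives the transposed enone C7(=O)–C8=C9 and erases the C9 stereocentre.

Step 12
Reactants: 19 C3,C7-diketo tricycle with the C8=C9 enone
Product: 20 C1-hydroxy C3,C7-diketone
Conditions: HF·pyridine, pyridine, THF, 0 °C to rt
Reagents that add atoms: none
Why: Buffered fluoride desilylation should free the hindered secondary C1 hydroxyl without the base that would provoke retro-aldol or elimination of the β-hydroxy ketone.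

Step 13
Reactants: 20 C1-hydroxy C3,C7-diketone; 21 (E)-2-methylbut-2-enal
Product: 22 C1 tiglate C3 alcohol
Conditions: SmI2 (0.3 equiv, premixed with 21), 21 (8 equiv), THF, −10 °C
Reagents that add atoms: none
Why: In the Evans–Tishchenko reduction the C1 hemiacetal of the conjugated aldehyde, which has no α-hydrogen, should pass its hydride within a samarium chelate to the C3 ketone on the face of the C1 oxygen, which sets C3 anti to C1 as (R) and leaves the aldehyde as the C1 tiglate.

Step 14
Reactants: 22 C1 tiglate C3 alcohol; 23 3-methylbutanoyl chloride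
Product: 24 target, C1 tiglate C3 isovalerate (1R,3R,5S,6R,10R,11R)
Conditions: 23, DMAP, Et3N, CH2Cl2, 0 °C to rt
Reagents that add atoms: none
Why: DMAP-catalysed acylation should esterify the remaining secondary hydroxyl, and the trans-1,3 arrangement of the two oxygens across the rigid ring should prevent acyl migration.

Compound list
1 | (S)-4-benzyl-3-propionyl-1,3-oxazolidin-2-one | CCC(=O)N1[C@@H](Cc2ccccc2)COC1=O | starting material
2 | allyl iodide | C=CCI | starting material
3 | (S)-4-benzyl-3-[(R)-2-methylpent-4-enoyl]-1,3-oxazolidin-2-one | C=CC[C@@H](C)C(=O)N1[C@@H](Cc2ccccc2)COC1=O | intermediate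
4 | (R)-2-methylpent-4-en-1-ol | C=CC[C@@H](C)CO | intermediate
5 | 2-(triphenylphosphoranylidene)propanal | CC(C=O)=P(c1ccccc1)(c1ccccc1)c1ccccc1 | starting material
6 | (R)-2-methylpent-4-enal | C=CC[C@@H](C)C=O | intermediate (not isolated)
7 | (2E,4R)-2,4-dimethylhepta-2,6-dienal | C=CC[C@@H](C)/C=C(\C)C=O | intermediate
8 | 3-methylbut-3-en-2-one | CC(=O)C(C)=C | starting material
9 | (5R,6E,8R)-5-hydroxy-2,6,8-trimethylundeca-1,6,10-trien-3-one | C=CC[C@@H](C)/C=C(\C)[C@H](O)CC(=O)C(C)=C | intermediate
10 | (5R,6E,8R)-5-[(tert-butyldimethylsilyl)oxy]-2,6,8-trimethylundeca-1,6,10-trien-3-one | C=CC[C@@H](C)/C=C(\C)[C@H](O[Si](C)(C)C(C)(C)C)CC(=O)C(C)=C | intermediate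
11 | acrylic acid | C=CC(=O)O | starting material
12 | (2E,5R,6E,8R)-8-[(tert-butyldimethylsilyl)oxy]-5,7,11-trimethyl-10-oxododeca-2,6,11-trienoic acid | OC(=O)/C=C/C[C@@H](C)/C=C(\C)[C@H](O[Si](C)(C)C(C)(C)C)CC(=O)C(C)=C | intermediate
13 | (2E,5R,6E,8R)-8-[(tert-butyldimethylsilyl)oxy]-5,7,11-trimethyl-10-oxododeca-2,6,11-trienoyl chloride | ClC(=O)/C=C/C[C@@H](C)/C=C(\C)[C@H](O[Si](C)(C)C(C)(C)C)CC(=O)C(C)=C | intermediate (not isolated)
14 | (3Z,5R,6E,8R)-8-[(tert-butyldimethylsilyl)oxy]-5,7,11-trimethyldodeca-1,3,6,11-tetraene-1,10-dione (vinylketene) | O=C=C/C=C\[C@@H](C)/C=C(\C)[C@H](O[Si](C)(C)C(C)(C)C)CC(=O)C(C)=C | intermediate (not isolated)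
15 | 7-[(1R)-1-(tert-butyldimethylsilyloxy)-4-methyl-3-oxopent-4-enyl]-4,7-dimethylbicyclo[3.1.1]hept-2-en-6-one; skeleton locants: C5 ketone, C7=C8 alkene, C9 (R) with methyl on the face of C5, C11 methyl syn to the C7–C9 bridge, C6 and C10 arranged as in the target | O=C1[C@H]2C=C[C@@H](C)[C@@H]1[C@@]2(C)[C@H](O[Si](C)(C)C(C)(C)C)CC(=O)C(C)=C | intermediate
16 | tricycle of the target skeleton with C1 OTBS (R), C3 ketone, C4 gem-dimethyl, C5 tertiary hydroxyl on the face of the C7–C9 bridge, C7=C8 alkene, C9 methyl (R), C11 methyl | CC(C)(C)[Si](C)(C)O[C@@H]1CC(=O)C(C)(C)[C@]2(O)[C@H]3C=C[C@@H](C)[C@@H]2[C@]31C | intermediate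
17 | C5 methyl oxalate of 16 | CC(C)(C)[Si](C)(C)O[C@@H]1CC(=O)C(C)(C)[C@]2(OC(=O)C(=O)OC)[C@H]3C=C[C@@H](C)[C@@H]2[C@]31C | intermediate
18 | tricycle with C1 OTBS (R), C3 ketone, C5 hydrogen (C4 anti to the C7–C9 bridge), C7=C8 alkene, C9 methyl (R) | CC(C)(C)[Si](C)(C)O[C@@H]1CC(=O)C(C)(C)[C@@H]2[C@H]3C=C[C@@H](C)[C@@H]2[C@]31C | intermediate
19 | tricycle with C1 OTBS (R), C3 ketone, C7 ketone conjugated to C8=C9(Me) | CC(C)(C)[Si](C)(C)O[C@@H]1CC(=O)C(C)(C)[C@@H]2[C@H]3C(=O)C=C(C)[C@@H]2[C@]31C | intermediate
20 | tricycle with C1 hydroxyl (R), C3 ketone, C7 enone | O[C@@H]1CC(=O)C(C)(C)[C@@H]2[C@H]3C(=O)C=C(C)[C@@H]2[C@]31C | intermediate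
21 | (E)-2-methylbut-2-enal | C/C=C(\C)C=O | starting material
22 | tricycle with C1 tiglate (R), C3 hydroxyl (R, trans to the C1 oxygen), C7 enone | C/C=C(\C)C(=O)O[C@@H]1C[C@@H](O)C(C)(C)[C@@H]2[C@H]3C(=O)C=C(C)[C@@H]2[C@]31C | intermediate
23 | 3-methylbutanoyl chloride (isovaleryl chloride) | CC(C)CC(=O)Cl | starting material
24 | target: C1 (E)-2-methylbut-2-enoate, C3 3-methylbutanoate, C7 enone, (1R,3R,5S,6R,10R,11R) in skeleton locants | C/C=C(\C)C(=O)O[C@@H]1C[C@@H](OC(=O)CC(C)C)C(C)(C)[C@@H]2[C@H]3C(=O)C=C(C)[C@@H]2[C@]31C | target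

Total step count: 14. Longest linear sequence: 14 steps (from 1).

Steps most likely to fail

Step 7. The vinylketene may form mainly as the (E)-isomer, which cannot close. Prolonged heating with Et3N may also strip silanol from the β-silyloxy ketone or oligomerise the isopropenyl ketone, and the allylic C1 centre may erode facial control. Fallback, from 7 and back at 15: the cycloaddition is run before the aldol, on a chain that holds only the reacting groups and so tolerates forcing conditions. Luche reduction of 7 (NaBH4, CeCl3·7H2O, MeOH) gives allylic alcohol F1, and TBSCl with imidazole gives silyl ether F2. Cross-metathesis with 11 gives dienoic acid F3. Oxalyl chloride and then Et3N in toluene at reflux give, through acid chloride F4 and vinylketene F5, bicyclic ketone F6. HF·pyridine gives alcohol F7 and Dess–Martin periodinane gives keto aldehyde F8. The boron aldol of 8 under (−)-Ipc2BCl gives hydroxy enone F9, and TBSOTf with 2,6-lutidine returns 15.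

Step 8. Conjugate reduction may end in simple protonation of the hindered copper enolate, or hydride may add to the strained ketone, before the C4–C5 bond forms. Fallback, from 15 and back at 16: 1,4-hydrosilylation of the enone (Et3SiH, RhCl(PPh3)3, benzene, 50 °C) gives the isolable tetrasubstituted silyl enol ether F10. TiCl4 in CH2Cl2 at −78 °C then closes the ring to 16 by an intramolecular Mukaiyama aldol addition.

Step 11. Hydrogen abstraction at the shielded C9–H may be slow, and oxygen may be captured at C9 or at other C–H bonds, giving mixtures or over-oxidation. Fallback, from 18 and back at 19: 3-chloroperbenzoic acid epoxidises C7=C8 on the face of C5 to epoxide F11. TMSOTf and DBU open it by anti elimination of the C9 hydrogen to the allylic trimethylsilyl ether F12. Dilute citric acid in methanol frees allylic alcohol F13, and Dess–Martin periodinane gives 19.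

Further compounds
F1 | step 7 | (2E,4R)-2,4-dimethylhepta-2,6-dien-1-ol | C=CC[C@@H](C)/C=C(\C)CO
F2 | step 7 | tert-butyldimethylsilyl ether of F1 | C=CC[C@@H](C)/C=C(\C)CO[Si](C)(C)C(C)(C)C
F3 | step 7 | (2E,5R,6E)-8-[(tert-butyldimethylsilyl)oxy]-5,7-dimethylocta-2,6-dienoic acid | OC(=O)/C=C/C[C@@H](C)/C=C(\C)CO[Si](C)(C)C(C)(C)C
F4 | step 7 | acid chloride of F3 | ClC(=O)/C=C/C[C@@H](C)/C=C(\C)CO[Si](C)(C)C(C)(C)C
F5 | step 7 | (3Z,5R,6E)-8-[(tert-butyldimethylsilyl)oxy]-5,7-dimethylocta-1,3,6-trien-1-one (vinylketene) | O=C=C/C=C\[C@@H](C)/C=C(\C)CO[Si](C)(C)C(C)(C)C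
F6 | step 7 | 7-[(tert-butyldimethylsilyloxy)methyl]-4,7-dimethylbicyclo[3.1.1]hept-2-en-6-one (C9 R, ring centres as in 15) | O=C1[C@H]2C=C[C@@H](C)[C@@H]1[C@@]2(C)CO[Si](C)(C)C(C)(C)C
F7 | step 7 | 7-(hydroxymethyl)-4,7-dimethylbicyclo[3.1.1]hept-2-en-6-one (ring centres as in 15) | O=C1[C@H]2C=C[C@@H](C)[C@@H]1[C@@]2(C)CO
F8 | step 7 | 4,7-dimethyl-6-oxobicyclo[3.1.1]hept-2-ene-7-carbaldehyde (ring centres as in 15) | O=C1[C@H]2C=C[C@@H](C)[C@@H]1[C@@]2(C)C=O
F9 | step 7 | 7-[(1R)-1-hydroxy-4-methyl-3-oxopent-4-enyl]-4,7-dimethylbicyclo[3.1.1]hept-2-en-6-one (ring centres as in 15) | O=C1[C@H]2C=C[C@@H](C)[C@@H]1[C@@]2(C)[C@H](O)CC(=O)C(C)=C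
F10 | step 8 | triethylsilyl enol ether of 15 at C3 (C3=C4 tetrasubstituted) | O=C1[C@H]2C=C[C@@H](C)[C@@H]1[C@@]2(C)[C@H](O[Si](C)(C)C(C)(C)C)CC(O[Si](CC)(CC)CC)=C(C)C
F11 | step 11 | C7–C8 epoxide of 18 with the oxygen on the face of C5 | CC(C)(C)[Si](C)(C)O[C@@H]1CC(=O)C(C)(C)[C@@H]2[C@H]3[C@H]4O[C@H]4[C@@H](C)[C@@H]2[C@]31C
F12 | step 11 | C7 trimethylsilyl ether of the C8=C9 allylic alcohol (oxygen on the face of C5) | CC(C)(C)[Si](C)(C)O[C@@H]1CC(=O)C(C)(C)[C@@H]2[C@H]3[C@@H](O[Si](C)(C)C)C=C(C)[C@@H]2[C@]31C
F13 | step 11 | C7 allylic alcohol with C8=C9 (C1 OTBS, C3 ketone) | CC(C)(C)[Si](C)(C)O[C@@H]1CC(=O)C(C)(C)[C@@H]2[C@H]3[C@@H](O)C=C(C)[C@@H]2[C@]31C
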